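(The readings are calculated with constants of no real substance; noise was put on by code.)

The closed, stirred vessel at constant volume holds J and X with less Z than either earlier flask.

| flask | J | X | Z | remark | time |
|---|---|---|---|---|---|
| Tuesday's | 0.050 M | 1.02 equiv | 0.021 M | run made earlier |  |
| Saturday's | 0.050 M | 1.02 equiv | 0.033 M | run made earlier |  |
| flask | 0.050 M | 1.02 equiv | 0.0150 M |  | 10 d |

| run | time / d | G / % | J / % |
|---|---|---|---|
| Tuesday's | 2.08 | 60.4 | 39.5 |
| Tuesday's | 4.00 | 59.9 | 39.9 |
| Tuesday's | 6.00 | 59.7 | 40.2 |
| Tuesday's | 8.00 | 58.9 | 40.2 |
| Saturday's | 0.625 | 45.2 | 54.3 |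
| Saturday's | 1.67 | 45.4 | 55.3 |
| Saturday's | 3.00 | 44.4 | 55.7 |
| Saturday's | 8.00 | 41.8 | 57.9 |

(each reading ± 0.3 percentage points)

- each molecule carries two end groups: a chain counts once for every two ends that are left, dead ends included; the units are half of the end groups of the two monomers charged

- whether the average number of monomer units in a chain (unreacted monomers counted as chains of one) reaches 3.0 by 10 d (yes / no)
- average number of monomer units in a chain (unreacted monomers counted as chains of one) at 10 d

In Tuesday's run, G fell from 60.4 % to 58.9 % of the J charged between 2.08 d and 8.00 d while J rose from 39.5 % to 40.2 %, so these readings show J returning as links break. Units come to 101 % of the J charged, and chains are units less G, so length is units over units less G. Length 3.0 therefore needs G of 67.3 %.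

The reckoning here supposes that each Z takes one X end for good. That leaves X ends for links of 72.0 % of the J charged in this flask. This share, X equivalents less Z per J, is the link budget, an effective stoichiometric ratio. Tuesday's budget is 60.0 %, and its G reading ended at 58.9 %. Saturday's budget is 36.0 %, and its G reading fell from 45.2 % to 41.8 %, still above that budget.

This flask's budget exceeds the need by 4.7 percentage points, and a full budget gives length 3.48. This reckoning therefore says yes, if G in this flask comes as near its budget as Tuesday's last reading did, 1.1 points short.

The forecast says yes, with length 3.1, on its own ground: “Links form in a fast equilibrium that Z suppresses”.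

The flask gives yes, with length 3.23 at 10 d.

    X + Z → L (k = 16.0 M⁻¹ h⁻¹)
    J + X ⇌ G + D (K = 72.0, k = 5.30 M⁻¹ h⁻¹)

The flask passed length 3.0 at 0.877 d. At 10.0 d, with Z down to 0.0439 % of its charge, G of 69.8 % and free X of 2.23 % of the J charged add up to 72.0 %, against a budget of 72.0 %. Tuesday's flask shows what more Z does: its budget of 60.0 % lies below the 67.3 % that length 3.0 needs, and its last G reading, 58.9 % at 8.00 d, corresponds to a length of 2.40.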